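**Retrosynthetic overview**
1. Target ⇐ desilylation/demethylation and C3 aroylation of bicyclic enol ether 29 with aroyl chloride 35 (fragment 3, from catechol).
2. 29 ⇐ palladium-catalysed coupling of the C5–H bridgehead of core 14 (fragment 1) with allylic carbonate 26 (fragment 2); this forms the C5–C1′ bond and the second quaternary bridgehead.
3. 14 ⇐ ring A closed onto ring B by Effenberger annulation of malonyl dichloride with silyl enol ether 11; the C7 stereocentre steers both bridgeheads.
4. 11 ⇐ cyclohexane-1,3-dione (ring B present from the start): decarboxylative asymmetric allylation sets C7, then carbonyl transposition and conjugate methylation.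
5. 26 ⇐ alkenyl iodide (from but-2-yn-1-ol) plus Weinreb amide (from 4-methylpent-3-enoic acid); CBS reduction sets C4′.

Assumption: the target SMILES is one enol tautomer of a 3-acyl-2,4,9-trione; the tautomers interconvert freely, so this tautomer is taken as the compound obtained.
Conventions: prenyl = 3-methylbut-2-en-1-yl; TBS = tert-butyldimethylsilyl. Bicyclic numbering: C1 prenyl bridgehead, C2–C3–C4 enol-dione bridge, C5 second bridgehead, C7 CH(prenyl), C8 CMe2, C9 bridging ketone. In every bicyclic compound the C2–C4 bridge is anti to the C7 prenyl group; bridgehead CIP letters change along the route only because substituent priorities change.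

**Fragment 1 (core)**

Step 1
Reactants: 1 cyclohexane-1,3-dione; 2 prenyl bromide
Product: 3 2-prenylcyclohexane-1,3-dione
Conditions: KOH (1 equiv), H2O, 0 → 23 °C
Reagents that add atoms: none
Why: C-alkylation of the 1,3-dione enolate by the soft allylic bromide in water (hydrogen bonding shields oxygen) gives the 2-substituted dione; no stereocentre is formed.

Step 2
Reactants: 3 2-prenylcyclohexane-1,3-dione
Product: 4 3-methoxy-2-prenylcyclohex-2-en-1-one
Conditions: Me2SO4, K2CO3, acetone, 56 °C
Reagents that add atoms: dimethyl sulfate, COS(=O)(=O)OC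
Why: Base-mediated O-methylation of the enolised dione (vinylogous ester formation) avoids the acid that would cyclise the prenyl group onto the enol.

Step 3
Reactants: 4 3-methoxy-2-prenylcyclohex-2-en-1-one
Product: 6 allyl 5-methoxy-6-prenylcyclohexa-1,5-dien-1-yl carbonate, via lithium dienolate 5 (not isolated)
Conditions: LiN(iPr)2, THF, −78 °C; then TMEDA, allyl chloroformate, −78 → 0 °C
Reagents that add atoms: allyl chloroformate, C=CCOC(=O)Cl
Why: Kinetic α′-deprotonation of the vinylogous ester (Stork–Danheiser regiochemistry) and O-acylation of the TMEDA-solvated dienolate by the chloroformate give the allyl enol carbonate.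

Step 4
Reactants: 6 allyl 5-methoxy-6-prenylcyclohexa-1,5-dien-1-yl carbonate
Product: 7 (6S)-6-allyl-3-methoxy-2-prenylcyclohex-2-en-1-one
Conditions: Pd2(dba)3·CHCl3 (2.5 mol %), (S,S)-ANDEN-phenyl Trost ligand (5.5 mol %), 1,4-dioxane, 23 °C
Reagents that add atoms: none
Why: Decarboxylative asymmetric allylic alkylation (Tsuji–Trost type): zerovalent palladium ionises the carbonate, CO2 is lost, and the α′-enolate recombines with the π-allyl complex inside the chiral pocket under neutral conditions, setting the tertiary C6 centre (future C7) as S without epimerisation; the ligand enantiomer is the one that gives 6S, to be confirmed by rotation at this stage, with its antipode used if the sense is opposite.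

Step 5
Reactants: 7 (6S)-6-allyl-3-methoxy-2-prenylcyclohex-2-en-1-one
Product: 8 (6S)-3-methoxy-2,6-diprenylcyclohex-2-en-1-one
Conditions: 2-methylbut-2-ene (excess), second-generation Grubbs catalyst RuCl2(PCy3)(H2IMes)(=CHPh) (5 mol %), CH2Cl2, 40 °C
Reagents that add atoms: 2-methylbut-2-ene, CC=C(C)C
Why: Olefin cross-metathesis converts the only monosubstituted alkene into a prenyl group; the trisubstituted prenyl alkene and the enol ether double bond are inert and C6 is untouched.

Step 6
Reactants: 8 (6S)-3-methoxy-2,6-diprenylcyclohex-2-en-1-one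
Product: 10 (4S)-3-methyl-2,4-diprenylcyclohex-2-en-1-one, via tertiary carbinol 9 (not isolated)
Conditions: MeLi, CeCl3, THF, −78 °C; then 1 M aq HCl, THF, 23 °C
Reagents that add atoms: methyllithium, [Li]C
Why: Stork–Danheiser carbonyl transposition: the weakly basic organocerium adds 1,2 without enolising the α′ centre (so it stays S), and acid hydrolysis of the enol ether with dehydration gives the transposed enone.

Step 7
Reactants: 10 (4S)-3-methyl-2,4-diprenylcyclohex-2-en-1-one
Product: 11 {[(4S)-3,3-dimethyl-2,4-diprenylcyclohex-1-en-1-yl]oxy}trimethylsilane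
Conditions: MeMgBr (2 equiv), CuBr·SMe2 (10 mol %), TMSCl, HMPA, THF, −78 → −30 °C; Et3N quench
Reagents that add atoms: methylmagnesium bromide, C[Mg]Br; chlorotrimethylsilane, C[Si](C)(C)Cl
Why: Copper-catalysed conjugate addition accelerated by TMSCl/HMPA builds the gem-dimethyl carbon (future C8) and traps the enolate regiospecifically as the tetrasubstituted silyl enol ether; no new stereocentre arises.

Step 8
Reactants: 11 {[(4S)-3,3-dimethyl-2,4-diprenylcyclohex-1-en-1-yl]oxy}trimethylsilane; 12 malonyl dichloride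
Product: 13 (1R,5S,7R)-4-hydroxy-8,8-dimethyl-1,7-diprenylbicyclo[3.3.1]non-3-ene-2,9-dione (C5–H; bridge anti to the C7 prenyl)
Conditions: CH2Cl2, −20 → 23 °C, 24 h
Reagents that add atoms: none
Why: Effenberger α,α′-annulation: the silyl enol ether is C-acylated at C1 by axial attack anti to the equatorial C7 prenyl, and the tethered acyl chloride (or ketene) then acylates C5 on the same face, so C7 fixes both bridgeheads and ring A closes with the prenyl exo.

Step 9
Reactants: 13 (1R,5S,7R)-4-hydroxy-8,8-dimethyl-1,7-diprenylbicyclo[3.3.1]non-3-ene-2,9-dione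
Product: 14 (1R,5S,7R)-2-methoxy-8,8-dimethyl-1,7-diprenylbicyclo[3.3.1]non-2-ene-4,9-dione
Conditions: Me2SO4, K2CO3, acetone, 56 °C; chromatography
Reagents that add atoms: dimethyl sulfate, COS(=O)(=O)OC
Why: Williamson-type O-methylation of the enolised β-diketone gives both vinylogous esters; 14 (OMe at C2, leaving C5–H flanked by the C4 and C9 carbonyls) is separated and the 4-methoxy isomer is returned to 13 with LiOH.

**Fragment 2 (side chain)**

Step 10
Reactants: 15 but-2-yn-1-ol
Product: 16 tert-butyl(but-2-yn-1-yloxy)dimethylsilane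
Conditions: TBSCl, imidazole, CH2Cl2, 23 °C
Reagents that add atoms: tert-butyldimethylsilyl chloride, CC(C)(C)[Si](C)(C)Cl
Why: Standard silylation protects the primary alcohol before the organometallic steps.

Step 11
Reactants: 16 tert-butyl(but-2-yn-1-yloxy)dimethylsilane
Product: 18 tert-butyl{[(2E)-3-iodobut-2-en-1-yl]oxy}dimethylsilane, via alkenylzirconocene chloride 17 (not isolated)
Conditions: Cp2Zr(H)Cl (1.8 equiv), THF, 50 °C; then I2, 0 °C
Reagents that add atoms: iodine, II
Why: Syn-hydrozirconation; with excess Cp2Zr(H)Cl the alkenylzirconium equilibrates to the isomer with Zr on the methyl-bearing carbon, and iodinolysis with retention gives the E iodide (methyl cis to the CH2O carbon).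

Step 12
Reactants: 19 4-methylpent-3-enoic acid
Product: 20 N-methoxy-N,4-dimethylpent-3-enamide
Conditions: MeNHOMe·HCl, EDC·HCl, Et3N, DMAP (cat.), CH2Cl2, 0 → 23 °C
Reagents that add atoms: N,O-dimethylhydroxylamine hydrochloride, CNOC.Cl
Why: Carbodiimide amidation gives the Weinreb amide under mild conditions that do not move the β,γ double bond.

Step 13
Reactants: 18 tert-butyl{[(2E)-3-iodobut-2-en-1-yl]oxy}dimethylsilane; 20 N-methoxy-N,4-dimethylpent-3-enamide
Product: 22 (2E)-1-(tert-butyldimethylsilyloxy)-3,7-dimethylocta-2,6-dien-4-one, via alkenyllithium 21 (not isolated)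
Conditions: t-BuLi (2 equiv), Et2O, −78 °C; then 20, −78 → −20 °C; aq NH4Cl
Reagents that add atoms: none
Why: Iodine–lithium exchange proceeds with retention of alkene geometry, and Weinreb ketone synthesis (chelated tetrahedral intermediate, no over-addition) gives the E enone; the neutral quench keeps the skipped alkene out of conjugation.

Step 14
Reactants: 22 (2E)-1-(tert-butyldimethylsilyloxy)-3,7-dimethylocta-2,6-dien-4-one
Product: 23 (2E,4S)-1-(tert-butyldimethylsilyloxy)-3,7-dimethylocta-2,6-dien-4-ol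
Conditions: (R)-2-methyl-CBS-oxazaborolidine (15 mol %), catecholborane, toluene, −78 °C
Reagents that add atoms: none
Why: Corey–Bakshi–Shibata reduction: the α-methyl enone arm acts as the large group, so the (R)-catalyst delivers hydride to the face that gives the 4S allylic alcohol, with 1,2-selectivity.

Step 15
Reactants: 23 (2E,4S)-1-(tert-butyldimethylsilyloxy)-3,7-dimethylocta-2,6-dien-4-ol
Product: 24 (2E,4S)-1,4-bis(tert-butyldimethylsilyloxy)-3,7-dimethylocta-2,6-diene
Conditions: TBSCl, imidazole, DMF, 23 °C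
Reagents that add atoms: tert-butyldimethylsilyl chloride, CC(C)(C)[Si](C)(C)Cl
Why: Silylation of the secondary allylic alcohol; the carbinol centre is not touched.

Step 16
Reactants: 24 (2E,4S)-1,4-bis(tert-butyldimethylsilyloxy)-3,7-dimethylocta-2,6-diene
Product: 25 (2E,4S)-4-(tert-butyldimethylsilyloxy)-3,7-dimethylocta-2,6-dien-1-ol
Conditions: HF·pyridine, pyridine, THF, 0 °C
Reagents that add atoms: none
Why: Selective desilylation: the unhindered primary allylic silyl ether is cleaved much faster than the secondary one flanked by the trisubstituted alkene.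

Step 17
Reactants: 25 (2E,4S)-4-(tert-butyldimethylsilyloxy)-3,7-dimethylocta-2,6-dien-1-ol
Product: 26 (2E,4S)-4-(tert-butyldimethylsilyloxy)-3,7-dimethylocta-2,6-dien-1-yl methyl carbonate
Conditions: methyl chloroformate, pyridine, CH2Cl2, 0 °C
Reagents that add atoms: methyl chloroformate, COC(=O)Cl
Why: Acylation of the primary alcohol gives a stable allylic carbonate that ionises readily on zerovalent palladium.

**Fragment union**

Step 18
Reactants: 14 (1R,5S,7R)-2-methoxy-8,8-dimethyl-1,7-diprenylbicyclo[3.3.1]non-2-ene-4,9-dione; 26 (2E,4S)-4-(tert-butyldimethylsilyloxy)-3,7-dimethylocta-2,6-dien-1-yl methyl carbonate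
Product: 29 (1R,5S,7R)-5-[(2E,4S)-4-(tert-butyldimethylsilyloxy)-3,7-dimethylocta-2,6-dien-1-yl]-2-methoxy-8,8-dimethyl-1,7-diprenylbicyclo[3.3.1]non-2-ene-4,9-dione, via bridgehead lithium compound 27 (not isolated), via bridgehead zinc chloride 28 (not isolated)
Conditions: LiN(iPr)2 (1.2 equiv), THF, −78 °C; ZnCl2 (1.3 equiv), −78 → −20 °C; then 26 (1.2 equiv), Pd2(dba)3 (2.5 mol %), tri(2-furyl)phosphine (10 mol %), THF, −20 → 23 °C
Reagents that add atoms: none
Why: Proposed new method: palladium-catalysed Negishi-type allylation of a bridgehead α,α′-diketo organozinc made by C–H lithiation/zincation; C5–H of 14 is the only α′ proton of the vinylogous ester and, flanked by the C4 and C9 carbonyls, is removed by LiN(iPr)2 to give a configurationally locked σ-carbanion that cannot become an O-bound enolate (Bredt), zerovalent palladium ionises 26 to a cationic π-allyl complex whose methoxide counter-ion assists Zn-to-Pd transfer, the resulting bridgehead-alkyl(allyl)palladium has no β-hydride elimination pathway (it would need a bridgehead alkene) and reductively eliminates at the unsubstituted allyl terminus with the E geometry kept because syn/anti exchange would need a tertiary σ-allyl, the π-acidic phosphine speeds this step, and the bicycle fixes the new quaternary centre; the closest known reactions are Negishi couplings of alkylzinc and Reformatsky reagents with allylic electrophiles and the stoichiometric bridgehead lithiation–alkylation of such enol ethers.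

**Fragment 3 (aroyl unit)**

Step 19
Reactants: 30 catechol
Product: 31 4-bromobenzene-1,2-diol
Conditions: NBS (1.0 equiv), HBF4·OEt2 (cat.), MeCN, −30 → 23 °C
Reagents that add atoms: N-bromosuccinimide, O=C1CCC(=O)N1Br
Why: Electrophilic aromatic bromination occurs para to one hydroxyl, and one equivalent at low temperature stops at the monobromide.

Step 20
Reactants: 31 4-bromobenzene-1,2-diol
Product: 32 4-bromo-1,2-bis(tert-butyldimethylsilyloxy)benzene
Conditions: TBSCl (2.3 equiv), imidazole, DMF, 23 °C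
Reagents that add atoms: tert-butyldimethylsilyl chloride, CC(C)(C)[Si](C)(C)Cl
Why: Bis-silylation gives phenol protection that survives organolithiums and leaves later with fluoride.

Step 21
Reactants: 32 4-bromo-1,2-bis(tert-butyldimethylsilyloxy)benzene
Product: 34 3,4-bis(tert-butyldimethylsilyloxy)benzoic acid, via aryllithium 33 (not isolated)
Conditions: n-BuLi, THF, −78 °C; then CO2, −78 → 0 °C; dilute HCl to pH 4
Reagents that add atoms: carbon dioxide, O=C=O
Why: Bromine–lithium exchange then carboxylation; the lithium is meta/para to the silyloxy groups, so no silyl migration occurs.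

Step 22
Reactants: 34 3,4-bis(tert-butyldimethylsilyloxy)benzoic acid
Product: 35 3,4-bis(tert-butyldimethylsilyloxy)benzoyl chloride
Conditions: 1-chloro-N,N,2-trimethylprop-1-en-1-amine, CH2Cl2, 0 → 23 °C
Reagents that add atoms: 1-chloro-N,N,2-trimethylprop-1-en-1-amine (Ghosez reagent), CC(C)=C(Cl)N(C)C
Why: Acid chloride formation under neutral conditions (no HCl) keeps the aryl silyl ethers intact.

**Endgame**

Step 23
Reactants: 29 bridgehead-coupled enol ether (see step 18); 35 3,4-bis(tert-butyldimethylsilyloxy)benzoyl chloride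
Product: 37 (1R,5R,7R)-3-[3,4-bis(tert-butyldimethylsilyloxy)benzoyl]-5-[(2E,4S)-4-(tert-butyldimethylsilyloxy)-3,7-dimethylocta-2,6-dien-1-yl]-2-methoxy-8,8-dimethyl-1,7-diprenylbicyclo[3.3.1]non-2-ene-4,9-dione, via C3-lithio enol ether 36 (not isolated)
Conditions: lithium 2,2,6,6-tetramethylpiperidide (1.3 equiv), THF, −78 °C; then 35, −78 → −40 °C
Reagents that add atoms: none
Why: α-Lithiation of the vinylogous ester at the vinylic C3–H (the only acidic C–H left, both bridgeheads being quaternary) and C-acylation by the aroyl chloride; no stereocentre is affected.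

Step 24
Reactants: 37 tris-silylated 3-aroyl enol ether (see step 23)
Product: 38 (1R,5R,7R)-3-(3,4-dihydroxybenzoyl)-5-[(2E,4S)-4-hydroxy-3,7-dimethylocta-2,6-dien-1-yl]-2-methoxy-8,8-dimethyl-1,7-diprenylbicyclo[3.3.1]non-2-ene-4,9-dione
Conditions: Bu4NF (3.5 equiv), AcOH (3.5 equiv), THF, 0 → 23 °C, argon
Reagents that add atoms: none
Why: Buffered fluoride desilylation removes the two aryl and the secondary alkyl TBS groups without acid, which would cyclise prenyl groups onto the enol.

Step 25
Reactants: 38 methyl enol ether of the target (see step 24)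
Product: 39 target, (1S,5S,7R)-3-(3,4-dihydroxybenzoyl)-4-hydroxy-5-[(2E,4S)-4-hydroxy-3,7-dimethylocta-2,6-dien-1-yl]-8,8-dimethyl-1,7-diprenylbicyclo[3.3.1]non-3-ene-2,9-dione
Conditions: LiCl (10 equiv), DMSO, 120 °C, argon; dilute citric acid work-up
Reagents that add atoms: none
Why: Krapcho-type SN2 demethylation of the activated vinylogous methyl ester by chloride under neutral conditions frees the enol, which settles into the chelated tautomer of the target.

**Compound list**
1 | cyclohexane-1,3-dione | O=C1CCCC(=O)C1 | starting material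
2 | 1-bromo-3-methylbut-2-ene (prenyl bromide) | CC(C)=CCBr | starting material
3 | 2-prenylcyclohexane-1,3-dione | CC(C)=CCC1C(=O)CCCC1=O | intermediate
4 | 3-methoxy-2-prenylcyclohex-2-en-1-one | COC1=C(CC=C(C)C)C(=O)CCC1 | intermediate
5 | lithium 5-methoxy-6-prenylcyclohexa-1,5-dien-1-olate (not isolated) | [Li]OC1=CCCC(OC)=C1CC=C(C)C | intermediate
6 | allyl 5-methoxy-6-prenylcyclohexa-1,5-dien-1-yl carbonate | C=CCOC(=O)OC1=CCCC(OC)=C1CC=C(C)C | intermediate
7 | (6S)-6-allyl-3-methoxy-2-prenylcyclohex-2-en-1-one | C=CC[C@@H]1CCC(OC)=C(CC=C(C)C)C1=O | intermediate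
8 | (6S)-3-methoxy-2,6-diprenylcyclohex-2-en-1-one | CC(C)=CC[C@@H]1CCC(OC)=C(CC=C(C)C)C1=O | intermediate
9 | (6S)-3-methoxy-1-methyl-2,6-diprenylcyclohex-2-en-1-ol, both C1 epimers (not isolated) | CC(C)=CC[C@@H]1CCC(OC)=C(CC=C(C)C)C1(C)O | intermediate
10 | (4S)-3-methyl-2,4-diprenylcyclohex-2-en-1-one | CC(C)=CC[C@@H]1CCC(=O)C(CC=C(C)C)=C1C | intermediate
11 | {[(4S)-3,3-dimethyl-2,4-diprenylcyclohex-1-en-1-yl]oxy}trimethylsilane | CC(C)=CC[C@@H]1CCC(O[Si](C)(C)C)=C(CC=C(C)C)C1(C)C | intermediate
12 | propanedioyl dichloride (malonyl dichloride) | O=C(Cl)CC(=O)Cl | starting material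
13 | (1R,5S,7R)-4-hydroxy-8,8-dimethyl-1,7-diprenylbicyclo[3.3.1]non-3-ene-2,9-dione | CC(C)=CC[C@@H]1C[C@@H]2C(=O)[C@@](CC=C(C)C)(C(=O)C=C2O)C1(C)C | intermediate
14 | (1R,5S,7R)-2-methoxy-8,8-dimethyl-1,7-diprenylbicyclo[3.3.1]non-2-ene-4,9-dione | CC(C)=CC[C@@H]1C[C@@H]2C(=O)[C@@](CC=C(C)C)(C(OC)=CC2=O)C1(C)C | intermediate
15 | but-2-yn-1-ol | CC#CCO | starting material
16 | tert-butyl(but-2-yn-1-yloxy)dimethylsilane | CC#CCO[Si](C)(C)C(C)(C)C | intermediate
17 | chlorobis(cyclopentadienyl)[(2E)-4-(tert-butyldimethylsilyloxy)but-2-en-2-yl]zirconium (not isolated) | C/C(=C\CO[Si](C)(C)C(C)(C)C)[Zr](Cl)(C1C=CC=C1)C1C=CC=C1 | intermediate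
18 | tert-butyl{[(2E)-3-iodobut-2-en-1-yl]oxy}dimethylsilane | C/C(I)=C\CO[Si](C)(C)C(C)(C)C | intermediate
19 | 4-methylpent-3-enoic acid | CC(C)=CCC(=O)O | starting material
20 | N-methoxy-N,4-dimethylpent-3-enamide | CC(C)=CCC(=O)N(C)OC | intermediate
21 | [4-(tert-butyldimethylsilyloxy)but-2-en-2-yl]lithium, Li trans to the CH2O carbon (not isolated) | [Li]/C(C)=C/CO[Si](C)(C)C(C)(C)C | intermediate
22 | (2E)-1-(tert-butyldimethylsilyloxy)-3,7-dimethylocta-2,6-dien-4-one | CC(C)=CCC(=O)/C(C)=C/CO[Si](C)(C)C(C)(C)C | intermediate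
23 | (2E,4S)-1-(tert-butyldimethylsilyloxy)-3,7-dimethylocta-2,6-dien-4-ol | CC(C)(C)[Si](C)(C)OC/C=C(\C)[C@@H](O)CC=C(C)C | intermediate
24 | (2E,4S)-1,4-bis(tert-butyldimethylsilyloxy)-3,7-dimethylocta-2,6-diene | CC(C)(C)[Si](C)(C)OC/C=C(\C)[C@@H](O[Si](C)(C)C(C)(C)C)CC=C(C)C | intermediate
25 | (2E,4S)-4-(tert-butyldimethylsilyloxy)-3,7-dimethylocta-2,6-dien-1-ol | OC/C=C(\C)[C@@H](O[Si](C)(C)C(C)(C)C)CC=C(C)C | intermediate
26 | (2E,4S)-4-(tert-butyldimethylsilyloxy)-3,7-dimethylocta-2,6-dien-1-yl methyl carbonate | COC(=O)OC/C=C(\C)[C@@H](O[Si](C)(C)C(C)(C)C)CC=C(C)C | intermediate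
27 | C5-lithio derivative of 14, configuration as in 14 (not isolated) | CC(C)=CC[C@@H]1C[C@]2([Li])C(=O)[C@@](CC=C(C)C)(C(OC)=CC2=O)C1(C)C | intermediate
28 | C5-chlorozincio derivative of 14, configuration as in 14 (not isolated) | CC(C)=CC[C@@H]1C[C@]2([Zn]Cl)C(=O)[C@@](CC=C(C)C)(C(OC)=CC2=O)C1(C)C | intermediate
29 | (1R,5S,7R)-5-[(2E,4S)-4-(tert-butyldimethylsilyloxy)-3,7-dimethylocta-2,6-dien-1-yl]-2-methoxy-8,8-dimethyl-1,7-diprenylbicyclo[3.3.1]non-2-ene-4,9-dione | CC(C)=CC[C@@H]1C[C@]2(C/C=C(\C)[C@@H](O[Si](C)(C)C(C)(C)C)CC=C(C)C)C(=O)[C@@](CC=C(C)C)(C(OC)=CC2=O)C1(C)C | intermediate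
30 | benzene-1,2-diol (catechol) | Oc1ccccc1O | starting material
31 | 4-bromobenzene-1,2-diol | Oc1ccc(Br)cc1O | intermediate
32 | 4-bromo-1,2-bis(tert-butyldimethylsilyloxy)benzene | CC(C)(C)[Si](C)(C)Oc1ccc(Br)cc1O[Si](C)(C)C(C)(C)C | intermediate
33 | [3,4-bis(tert-butyldimethylsilyloxy)phenyl]lithium (not isolated) | [Li]c1ccc(O[Si](C)(C)C(C)(C)C)c(O[Si](C)(C)C(C)(C)C)c1 | intermediate
34 | 3,4-bis(tert-butyldimethylsilyloxy)benzoic acid | OC(=O)c1ccc(O[Si](C)(C)C(C)(C)C)c(O[Si](C)(C)C(C)(C)C)c1 | intermediate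
35 | 3,4-bis(tert-butyldimethylsilyloxy)benzoyl chloride | ClC(=O)c1ccc(O[Si](C)(C)C(C)(C)C)c(O[Si](C)(C)C(C)(C)C)c1 | intermediate
36 | C3-lithio derivative of 29 (not isolated) | CC(C)=CC[C@@H]1C[C@]2(C/C=C(\C)[C@@H](O[Si](C)(C)C(C)(C)C)CC=C(C)C)C(=O)[C@@](CC=C(C)C)(C(OC)=C([Li])C2=O)C1(C)C | intermediate
37 | (1R,5R,7R)-3-[3,4-bis(tert-butyldimethylsilyloxy)benzoyl]-5-[(2E,4S)-4-(tert-butyldimethylsilyloxy)-3,7-dimethylocta-2,6-dien-1-yl]-2-methoxy-8,8-dimethyl-1,7-diprenylbicyclo[3.3.1]non-2-ene-4,9-dione | CC(C)=CC[C@@H]1C[C@]2(C/C=C(\C)[C@@H](O[Si](C)(C)C(C)(C)C)CC=C(C)C)C(=O)[C@@](CC=C(C)C)(C(OC)=C(C(=O)c3ccc(O[Si](C)(C)C(C)(C)C)c(O[Si](C)(C)C(C)(C)C)c3)C2=O)C1(C)C | intermediate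
38 | (1R,5R,7R)-3-(3,4-dihydroxybenzoyl)-5-[(2E,4S)-4-hydroxy-3,7-dimethylocta-2,6-dien-1-yl]-2-methoxy-8,8-dimethyl-1,7-diprenylbicyclo[3.3.1]non-2-ene-4,9-dione | CC(C)=CC[C@@H]1C[C@]2(C/C=C(\C)[C@@H](O)CC=C(C)C)C(=O)[C@@](CC=C(C)C)(C(OC)=C(C(=O)c3ccc(O)c(O)c3)C2=O)C1(C)C | intermediate
39 | (1S,5S,7R)-3-(3,4-dihydroxybenzoyl)-4-hydroxy-5-[(2E,4S)-4-hydroxy-3,7-dimethylocta-2,6-dien-1-yl]-8,8-dimethyl-1,7-diprenylbicyclo[3.3.1]non-3-ene-2,9-dione | CC(C)=CC[C@@H]1C[C@]2(C/C=C(\C)[C@@H](O)CC=C(C)C)C(=O)[C@@](CC=C(C)C)(C(=O)C(C(=O)c3ccc(O)c(O)c3)=C2O)C1(C)C | target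

**Totals and risks**

Total step count: 25. Longest linear sequence: 13 steps (steps 1–9, 18, 23, 24, 25), which is 52 % of the total.

Step 8 is expected to be the lowest-yielding step, but the annulation is well established for this ring system, so it is not ranked among the three most likely failures below.

Step 18 (the new bridgehead coupling): the bridgehead zinc reagent may transmetalate too slowly, or the π-allyl complex may eliminate to a diene. The fallback uses known chemistry, sets out from 14 and 25, and comes back at 29. Alcohol 25 is converted with CBr4, PPh3 and 2,6-lutidine in CH2Cl2 at 0 °C into (2E,4S)-1-bromo-4-(tert-butyldimethylsilyloxy)-3,7-dimethylocta-2,6-diene F1. Enol ether 14 is lithiated at C5 with LiN(iPr)2 in THF at −78 °C to give 27 as in step 18, and 27 is alkylated directly by F1 (−78 → −20 °C) to give 29. This is the stoichiometric bridgehead lithiation–alkylation, with no transition metal.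

Step 4 (tertiary stereocentre by decarboxylative allylation): the enantiomeric excess may be eroded by proton transfer to the palladium enolate. The fallback sets out from 4 and comes back at 8, replacing steps 3–5. Condensation of 4 with (S)-1-amino-2-(methoxymethyl)pyrrolidine (TsOH cat., benzene, 80 °C) gives the hydrazone (S)-N-[3-methoxy-2-prenylcyclohex-2-en-1-ylidene]-2-(methoxymethyl)pyrrolidin-1-amine F2. LiN(iPr)2 in THF at −78 °C gives the lithium azaenolate F3, which is alkylated by prenyl bromide 2 at −100 °C to the (6S)-6-prenyl hydrazone F4. Two-phase hydrolysis with oxalic acid (Et2O/H2O) releases 8 and the auxiliary. The auxiliary-controlled alkylation installs prenyl directly in place of catalytic allylation plus metathesis.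

Step 7 (conjugate methylation of a tetrasubstituted, γ-branched enone): addition may stall or go 1,2. The fallback sets out from 10 and comes back at 11. DIBAL-H (CH2Cl2, −78 °C) reduces 10 to the allylic alcohol (4S)-3-methyl-2,4-diprenylcyclohex-2-en-1-ol F5. Hydroxyl-directed cyclopropanation (Et2Zn, CH2I2, CH2Cl2, 0 °C) gives (5S)-6-methyl-1,5-diprenylbicyclo[4.1.0]heptan-2-ol F6, and Dess–Martin periodinane gives the cyclopropyl ketone (5S)-6-methyl-1,5-diprenylbicyclo[4.1.0]heptan-2-one F7. Li in NH3/THF at −78 °C cleaves the exocyclic cyclopropane bond, which overlaps best with the carbonyl, giving the gem-dimethyl carbon and the regiodefined lithium enolate lithium (4S)-3,3-dimethyl-2,4-diprenylcyclohex-1-en-1-olate F8. After removal of ammonia, TMSCl/Et3N silylates F8 to 11.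

**Further compounds**
F1 | step 18 | (2E,4S)-1-bromo-4-(tert-butyldimethylsilyloxy)-3,7-dimethylocta-2,6-diene | BrC/C=C(\C)[C@@H](O[Si](C)(C)C(C)(C)C)CC=C(C)C
F2 | step 4 | (S)-N-[3-methoxy-2-prenylcyclohex-2-en-1-ylidene]-2-(methoxymethyl)pyrrolidin-1-amine | COC[C@@H]1CCCN1N=C1CCCC(OC)=C1CC=C(C)C
F3 | step 4 | lithium azaenolate of F2 (N-lithio dienamine) | COC[C@@H]1CCCN1N([Li])C1=CCCC(OC)=C1CC=C(C)C
F4 | step 4 | (S)-N-[(6S)-3-methoxy-2,6-diprenylcyclohex-2-en-1-ylidene]-2-(methoxymethyl)pyrrolidin-1-amine | COC[C@@H]1CCCN1N=C1[C@H](CC=C(C)C)CCC(OC)=C1CC=C(C)C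
F5 | step 7 | (4S)-3-methyl-2,4-diprenylcyclohex-2-en-1-ol (C1 epimers) | CC(C)=CC[C@@H]1CCC(O)C(CC=C(C)C)=C1C
F6 | step 7 | (5S)-6-methyl-1,5-diprenylbicyclo[4.1.0]heptan-2-ol (cyclopropane syn to OH) | CC(C)=CC[C@@H]1CCC(O)C2(CC=C(C)C)CC12C
F7 | step 7 | (5S)-6-methyl-1,5-diprenylbicyclo[4.1.0]heptan-2-one | CC(C)=CC[C@@H]1CCC(=O)C2(CC=C(C)C)CC12C
F8 | step 7 | lithium (4S)-3,3-dimethyl-2,4-diprenylcyclohex-1-en-1-olate | CC(C)=CC[C@@H]1CCC(O[Li])=C(CC=C(C)C)C1(C)C
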